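The route grows the benzene ring (ring A: C4a, C5, C6, C7, C8, C8a) onto a finished 4-pyranone (ring B). The target has its only ring-A oxygen at C5, which is bonded to C4a, while C8 is bonded to C8a; C5 can therefore begin as an ester carbon on pyranone C3 and C8 as a methyl carbon on pyranone C2. One anionic operation, lateral lithiation, conjugate addition to methyl acrylate (C8–C7) and Dieckmann closure (C6–C5), installs ring A as a cyclohexanone β-keto ester. Its precursor is a 2-methyl-4-pyranone-3-carboxylate carrying the pentadecyl chain at C6; ester loss and dehydrogenation then reveal the phenol.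

Key step: step 4

Remark: enolisable compounds are written as a single tautomer (the acyl Meldrum's acid as its enol, the β-keto ester as its keto form), and centres formed without control are racemic and drawn without configuration.

Step 1
Reactants: 1 palmitoyl chloride (hexadecanoyl chloride); 2 Meldrum's acid (2,2-dimethyl-1,3-dioxane-4,6-dione)
Product: 3 5-(1-hydroxyhexadecylidene)-2,2-dimethyl-1,3-dioxane-4,6-dione (palmitoyl Meldrum's acid, enol form)
Conditions: pyridine (2 equiv), CH2Cl2, 0 °C → rt; 1 M HCl wash
Reagents that add atoms: none
Why: C-acylation of the acidic methylene of Meldrum's acid by an acid chloride in the presence of pyridine is the standard entry to acyl Meldrum's acids, and the product rests as its hydrogen-bonded enol.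

Step 2
Reactants: 4 methyl acetoacetate
Product: 5 methyl (E)-3-(pyrrolidin-1-yl)but-2-enoate
Conditions: pyrrolidine (1.1 equiv), PhMe, reflux, Dean–Stark
Reagents that add atoms: pyrrolidine, C1CCNC1
Why: Enamine condensation of a secondary amine with the ketone carbonyl of a β-keto ester, driven by removal of water, should give the conjugated enamino ester, the E geometry being the stable one for a tertiary amino group.

Step 3
Reactants: 3 palmitoyl Meldrum's acid; 5 methyl (E)-3-(pyrrolidin-1-yl)but-2-enoate
Product: 8 methyl 2-methyl-4-oxo-6-pentadecyl-4H-pyran-3-carboxylate, via acylketene 6 (not isolated), via cyclic aminal 7 (not isolated)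
Conditions: PhMe, 100 °C, 3 (1.5 equiv) added slowly to 5; 1 M HCl wash
Reagents that add atoms: none
Why: Thermal retro-[4+2] fragmentation of the acyl Meldrum's acid releases acetone and CO2, the acylketene is captured in a formal [4+2] addition by the nucleophilic α-carbon and the amino-bearing carbon of the enamino ester, and β-elimination of pyrrolidine from the aminal leaves the 4-pyranone (the enamine version of the acylketene γ-pyranone synthesis), the amino-bearing carbon directing the enol oxygen away from the ester so that no 2-pyranone should form.

Step 4
Reactants: 8 methyl 2-methyl-4-oxo-6-pentadecyl-4H-pyran-3-carboxylate; 9 methyl acrylate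
Product: 12 methyl 4,5-dioxo-2-pentadecyl-5,6,7,8-tetrahydro-4H-chromene-6-carboxylate (racemic at C6), via lithium dienolate 10 (not isolated), via Michael-adduct ester enolate 11 (not isolated)
Conditions: LiN(SiMe3)2 (2.2 equiv), THF, −78 °C; 9 (1.1 equiv, slow addition), −78 → 0 °C; 1 M HCl
Reagents that add atoms: none
Why: LiN(SiMe3)2 deprotonates the C2 methyl group of 8 to the cross-conjugated lithium dienolate 10, whose exocyclic carbon adds 1,4 to methyl acrylate (new bond C8–C7), and the ester enolate 11 attacks the adjacent ring ester (new bond C6–C5) with loss of methoxide, after which the product rests as its stabilised β-keto ester enolate until the acidic quench. The closest known reaction type is the Staunton–Weinreb annulation, the tandem Michael–Dieckmann reaction of laterally lithiated ortho-methyl aryl esters with α,β-unsaturated carbonyl compounds, the 2-methyl-3-carboxylate of the pyranone being the heterocyclic counterpart of an ortho-toluate. Ring A closes in the 6-exo-trig mode, the enolate carbon attacking an ester carbonyl whose C=O lies outside the new six-membered ring. The one new stereocentre, C6, is formed without control, is racemic and enolisable, and is erased by the decarboxylation and aromatisation that follow. The step needs deprotonation at the C2 methyl group and not at the first CH2 of the pentadecyl chain, which is secured because only the methyl group is vinylogous to both the C4 ketone and the C3 ester and is the less hindered site. It also needs a single conjugate addition in preference to acrylate oligomerisation, which slow addition of 9 at −78 °C and the fast intramolecular trapping of 11 by the neighbouring ester should secure.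

Step 5
Reactants: 12 methyl 4,5-dioxo-2-pentadecyl-5,6,7,8-tetrahydro-4H-chromene-6-carboxylate
Product: 13 2-pentadecyl-7,8-dihydro-4H-chromene-4,5(6H)-dione
Conditions: LiCl (3 equiv), H2O (2 equiv), DMSO, 130 °C
Reagents that add atoms: none
Why: In this Krapcho dealkoxycarbonylation chloride removes the ester methyl group by SN2 attack, the β-keto carboxylate loses CO2 and water protonates the enolate, all under near-neutral conditions that should leave the pyranone and the C5 ketone intact and that remove the C6 stereocentre.

Step 6
Reactants: 13 2-pentadecyl-7,8-dihydro-4H-chromene-4,5(6H)-dione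
Product: 14 6-bromo-2-pentadecyl-7,8-dihydro-4H-chromene-4,5(6H)-dione (racemic)
Conditions: CuBr2 (2.1 equiv), EtOAc–CHCl3 (1:1), reflux
Reagents that add atoms: CuBr2, [Cu+2].[Br-].[Br-]
Why: CuBr2 α-brominates ketones through the copper-bound enol, and C6 is the only hydrogen-bearing α-carbon of the C5 ketone (C4a is fully substituted), as in the established bromination of ring-fused cyclohexenone vinylogous esters such as 4-oxotetrahydrobenzofurans; the racemic C6 centre is destroyed in the next step, and a bromide at C8 would lead to the same phenol.

Step 7
Reactants: 14 6-bromo-2-pentadecyl-7,8-dihydro-4H-chromene-4,5(6H)-dione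
Product: 16 5-hydroxy-2-pentadecyl-4H-chromen-4-one (target), via dienone tautomer 15 (not isolated)
Conditions: Li2CO3 (2 equiv), LiBr (2 equiv), DMF, 120 °C; dilute HCl work-up
Reagents that add atoms: none
Why: Carbonate-mediated dehydrobromination across C6–C7 gives the cross-conjugated dienone, which is the keto tautomer of the phenol and should aromatise at once by enolisation, the C5 hydroxyl gaining a hydrogen bond to the C4 carbonyl.

Compound list
1 | palmitoyl chloride (hexadecanoyl chloride) | CCCCCCCCCCCCCCCC(=O)Cl | starting material
2 | Meldrum's acid (2,2-dimethyl-1,3-dioxane-4,6-dione) | CC1(C)OC(=O)CC(=O)O1 | starting material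
3 | 5-(1-hydroxyhexadecylidene)-2,2-dimethyl-1,3-dioxane-4,6-dione | CCCCCCCCCCCCCCCC(O)=C1C(=O)OC(C)(C)OC1=O | intermediate
4 | methyl acetoacetate | CC(=O)CC(=O)OC | starting material
5 | methyl (E)-3-(pyrrolidin-1-yl)but-2-enoate | C/C(=C\C(=O)OC)N1CCCC1 | intermediate
6 | hexadecanoylketene (3-oxooctadec-1-en-1-one) | CCCCCCCCCCCCCCCC(=O)C=C=O | intermediate
7 | methyl 2-methyl-4-oxo-6-pentadecyl-2-(pyrrolidin-1-yl)-3,4-dihydro-2H-pyran-3-carboxylate (racemic, mixture of diastereomers) | CCCCCCCCCCCCCCCC1=CC(=O)C(C(=O)OC)C(C)(N2CCCC2)O1 | intermediate
8 | methyl 2-methyl-4-oxo-6-pentadecyl-4H-pyran-3-carboxylate | CCCCCCCCCCCCCCCc1cc(=O)c(C(=O)OC)c(C)o1 | intermediate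
9 | methyl acrylate | C=CC(=O)OC | starting material
10 | lithium 3-(methoxycarbonyl)-2-methylidene-6-pentadecyl-2H-pyran-4-olate | CCCCCCCCCCCCCCCC1=CC(O[Li])=C(C(=O)OC)C(=C)O1 | intermediate
11 | lithium ester enolate of methyl 2-(4-methoxy-4-oxobutyl)-4-oxo-6-pentadecyl-4H-pyran-3-carboxylate | CCCCCCCCCCCCCCCc1cc(=O)c(C(=O)OC)c(CCC=C(OC)O[Li])o1 | intermediate
12 | methyl 4,5-dioxo-2-pentadecyl-5,6,7,8-tetrahydro-4H-chromene-6-carboxylate (racemic) | CCCCCCCCCCCCCCCc1cc(=O)c2c(o1)CCC(C(=O)OC)C2=O | intermediate
13 | 2-pentadecyl-7,8-dihydro-4H-chromene-4,5(6H)-dione | CCCCCCCCCCCCCCCc1cc(=O)c2c(o1)CCCC2=O | intermediate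
14 | 6-bromo-2-pentadecyl-7,8-dihydro-4H-chromene-4,5(6H)-dione (racemic) | CCCCCCCCCCCCCCCc1cc(=O)c2c(o1)CCC(Br)C2=O | intermediate
15 | 2-pentadecyl-4H-chromene-4,5(8H)-dione | CCCCCCCCCCCCCCCc1cc(=O)c2c(o1)CC=CC2=O | intermediate
16 | 5-hydroxy-2-pentadecyl-4H-chromen-4-one | CCCCCCCCCCCCCCCc1cc(=O)c2c(O)cccc2o1 | target

Total step count: 7. Longest linear sequence: 6 steps (1, 3, 4, 5, 6, 7); step 2 is a one-step side branch.

Steps most likely to fail

Step 4. Anionic chain growth of the acrylate could outrun ring closure, lateral deprotonation could occur at the chain CH2, or the Michael adduct could fail to close. The fallback builds ring B onto a ready-made ring A and sets out from 3. Thermolysis of 3 (PhMe, 100 °C) in the presence of commercial cyclohexane-1,3-dione, followed by Et3N and catalytic DMAP to move any enol ester to carbon, should give 2-(3-oxooctadecanoyl)cyclohexane-1,3-dione F1. Cyclodehydration of the ring enol oxygen onto the side-chain ketone (TsOH, PhMe, reflux, Dean–Stark) should then give 13, where the route is rejoined.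

Step 3. The acylketene could be consumed by the pyrrolidine it releases, or by a second ketene, before the weakly nucleophilic enamino ester captures it. The fallback avoids both ketene and amine and sets out from 4. Commercial heptadec-1-yne is carboxylated (n-BuLi, THF, −78 °C; CO2) to octadec-2-ynoic acid F2 and converted with (COCl)2 and catalytic DMF into octadec-2-ynoyl chloride F3. C-acylation of the methoxymagnesium enolate of 4 (Mg(OMe)2, PhMe, 0 °C) should give methyl 2-acetyl-3-oxoicos-4-ynoate F4. Its acetyl enol oxygen should add 6-endo-dig to the ynone (K2CO3, acetone, rt) to give 8, where the route is rejoined.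

Step 6. Over-bromination, or electrophilic bromination at C3 of the pyranone, could compete with bromination at C6. The fallback uses no halogen and goes from 13 directly to 16. Aerobic dehydrogenation with divalent palladium (Pd(OCOCF3)2, 2-(dimethylamino)pyridine, TsOH, O2, DMSO, 80 °C) should form a palladium enolate at C6, which undergoes β-hydride elimination toward C7, and the dienone then tautomerises to the phenol. This fallback makes no new compound (F0).

Further compounds
F1 | step 4 | 2-(3-oxooctadecanoyl)cyclohexane-1,3-dione | CCCCCCCCCCCCCCCC(=O)CC(=O)C1C(=O)CCCC1=O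
F2 | step 3 | octadec-2-ynoic acid | CCCCCCCCCCCCCCCC#CC(=O)O
F3 | step 3 | octadec-2-ynoyl chloride | CCCCCCCCCCCCCCCC#CC(=O)Cl
F4 | step 3 | methyl 2-acetyl-3-oxoicos-4-ynoate | CCCCCCCCCCCCCCCC#CC(=O)C(C(C)=O)C(=O)OC
F0 | step 6 | none | none
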